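Assumption: ring atoms keep the target's numbering in every compound (C1 bears C7, C2 is the vinylic CH, C3 to C6 carry oxygen), the ring face holding O5 and O6 is called β, and the recombinant strain expressing toluene dioxygenase is treated as an available biocatalyst, not as a starting material.

## Structural features

The target is a single carbocycle, a cyclohex-1-ene in which C1 carries the exocyclic benzoyloxymethyl carbon C7 and C3, C4, C5 and C6 form an unbroken row of four oxygen-bearing stereocentres (3R,4S,5R,6R). O4, O5 and O6 lie on the β face and O3 on the α face, so C3/C4 are trans while C4/C5 and C5/C6 are cis. Only the primary allylic O7 and the secondary O5 are benzoylated, and O5 sits between two cis hydroxyls. The benzoates are the fragile part: base can move the O5 benzoyl to O4 or O6 and the O7 benzoyl to O6, the allylic C–O bonds at C3, C6 and C7 can ionise, and the ring is two eliminations away from an arene. The C7 skeleton is trivial. The real difficulty is absolute control at four adjacent carbinol carbons and, above all, placing one benzoyl on O5 and none on its cis neighbour O6. The key step uses the C7–C1=C2 unit together with the cis C5–O/C6–O pair: this is the imprint of a benzoate ring cis-dihydroxylated at the carbons ortho (C6) and meta (C5) to the carboxyl carbon. An enzyme can therefore write C5 and C6 into an achiral benzoate and leave a C1=C2–C3=C4 dienoate whose remote alkene later accepts O3 and O4.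

## Logic of the disconnections

16 to 15: the O3–Si and O4–Si bonds of a disiloxane bridge are cut last. Both benzoates are then already in place and the free triol never meets base. The forward step must use a fluoride source acidic enough that no acyl group migrates.

15 to 12 and 13: the O5–acyl bond is cut. A direct acylation of 12 would have to choose between two secondary hydroxyls and would favour the more exposed pseudo-equatorial O6, so a plan that strips the ketal and simply benzoylates twice has no reliable handle. The benzoyl is therefore delivered from 13 as a cyclic orthoester across O5/O6 (14), whose hydrolysis places the ester on the axial oxygen. The forward step demands a ring conformation with O5 axial, which is why O3 and O4 are tied diequatorially by one seven-membered bridge and not by two separate ethers.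

12 to 11: the two ketal C–O bonds at O5/O6 are restored. The ketal is the relay element for all later stereocontrol and is removed only when its oxygens must be told apart. The forward hydrolysis must spare the disiloxane and the allylic benzoate.

11 to 9 and 10: the O7–acyl bond is cut. O7 is the only free hydroxyl of 9, so no selectivity is asked of the forward acylation.

9 to 8: the two C7–H bonds are removed, returning C7 to the ester level. The ester is what the arene precursor offers, and it deactivates C1=C2 during the earlier oxidations. The forward reduction must be a clean 1,2-reduction that leaves ketal and silyl ether alone.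

8 to 7: the two Si–O bonds are cut, giving the free trans-diol. The forward step asks a bifunctional silyl chloride to bridge O3 and O4, which only a gauche (diequatorial) trans-diol can do.

7 to 6: the C3–O bond made by water is cut, giving the C3–C4 epoxide on the β face. One oxygen then sets two centres: O4 keeps the β orientation and O3 enters with inversion. The forward opening must occur at allylic C3 and not at C4.

6 to 4 (through 5): the two epoxide C–O bonds are cut, leaving the C3=C4 alkene. Direct peracid delivery would come from the open α face, so the forward sequence uses a halohydrin: the halogen takes the α face and water the β face, and ring closure puts oxygen syn to the ketal.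

4 to 2 and 3: the ketal C–O bonds are cut. The forward step only has to be faster than acid-catalysed dehydration of the dienediol.

2 to 1: the C5–O and C6–O bonds are cut and the ring rearomatises to an achiral commodity ester. All absolute stereochemistry is thereby reduced to one enzymatic step. Re-derivation confirms that the 5S,6R cis-diol 2 is spatially identical with C5/C6 of 16; C5 is R in 16 only because C4 outranks C6 once it carries oxygen.

## Other disconnections considered

Alternative 1: The cut is at C1–C6 and C2–C3. Furan A1 brings C3–C6 and a bridging oxygen, and 2-bromoacrolein A2 brings C1, C2 and C7. The forward key step is a catalytic asymmetric Diels–Alder reaction under the B-butyl oxazaborolidinone from N-tosyltryptophan A3, giving the exo-formyl oxanorbornene A4 (the antipode of A3 is chosen to match A4).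
- In its favour: two cheap achiral components deliver all seven carbons in one catalytic step. Exo cis-dihydroxylation of C4=C5 would fall syn to the bridge, so O4, O5 and the bridge oxygen retained on C6 come out all-cis. On relay of relative configuration this equals the ketal relay of the chosen plan. It needs no fermentation, and on that point it is the better plan.
- Against it: furan is a weak, reversible diene and A4 is prone to cycloreversion. A2 is a labile lachrymator. Enantiocontrol rests on a moisture-sensitive boron Lewis acid, whereas an enzyme pocket is expected to give essentially one enantiomer. The bridge holds O3 and O6 cis while the target has them trans, so one bridge C–O bond must be replaced with inversion after dehydrobromination. O5 still has to be distinguished from O4 inside a cis-diol.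
- Step economy is expected to be similar or slightly worse.

Alternative 2: The cut is at C1–C6 and C4–C5. Methyl (2E,4E)-5-(O-methylmandeloyloxy)penta-2,4-dienoate A5 (the auxiliary antipode giving the drawn ring configuration) and vinylene carbonate A6 would combine in a thermal endo Diels–Alder reaction to the all-cis cycloadduct A7.
- In its favour: one step creates the all-cis C4/C5/C6 oxygen triad, and O4 (ester) is already differentiated from O5/O6 (carbonate). On setting that triad in one operation it is the equal of the chosen plan, and it needs only ordinary glassware.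
- Against it: absolute control depends on a remote stoichiometric auxiliary on a flexible acyloxy diene, so facial selectivity is expected to be modest and diastereomers would need separation. A6 is a sluggish dienophile that needs prolonged heating. The C1 stereocentre is made only to be destroyed, and the alkene must be moved from C2=C3 to C1=C2 by epoxidation anti to the three oxygens and enolate-triggered epoxide opening. The O5/O6 pair again shares one protecting group.
- The chosen plan has the safer source of absolute configuration and no wasted stereocentre. Step counts are comparable.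

Alternative 3: The cut is at C1–C6 alone. The D-lyxo-configured (E)-enoate aldehyde A8 would be closed by trimethylphosphine A9 in an intramolecular Morita–Baylis–Hillman reaction to A10.
- In its favour: C3, C4 and C5 come from the chiral pool, so no enantioselective step is needed. A10 already has the C1=C2 enoate, and its oxygens are sorted into three classes (silyl ether on O3, ketal on O4/O5, free O6). On differentiation of O6 this is better than anything the chosen route has before its ninth step.
- Against it: A8 requires a multistep excursion from a sugar, including olefination, protecting-group changes and oxidation to an epimerisable α-alkoxy aldehyde. The new C6 centre is set by a reversible aldol step under substrate control whose sense is not assured. O5 must still be separated from O4 within the ketal.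
- Mechanistically it forms one C–C bond and one stereocentre where the chosen step forms two C–O bonds and two stereocentres. Overall it is expected to be longer.

Key step: step 1

## Route

Step 1
Reactants: 1 methyl benzoate
Product: 2 methyl (5S,6R)-5,6-dihydroxycyclohexa-1,3-diene-1-carboxylate
Conditions: recombinant E. coli whole cells expressing toluene dioxygenase (todC1C2BA), IPTG-induced, glucose-fed, aerated (O2), mineral medium pH 6.8–7.0, 30 °C, slow feed of 1; centrifuge, EtOAc extraction at pH 7
Reagents that add atoms: dioxygen, O=O
Why: The Rieske dioxygenase passes two electrons from NADH (regenerated by glucose metabolism) through its reductase and ferredoxin to a mononuclear non-heme iron site, where dioxygen is activated and both oxygen atoms are delivered to one face of the arene C5–C6 bond, leaving the C1=C2–C3=C4 dienoate. The closest known reaction type is the toluene dioxygenase cis-dihydroxylation of monosubstituted benzenes, alkyl benzoates included. No ring is closed. C5 and C6 are both set by the enzyme: the pocket orients the ester so that oxidation falls on the ortho and meta carbons of one enantiotopic edge, and the cis relationship follows from suprafacial transfer of a single O2 molecule. The step needs selectivity for the ortho/meta edge over the ipso/ortho edge, which this enzyme class provides for neutral esters. It also needs the diol to persist, which is secured because the host lacks the diol dehydrogenase that would rearomatise it and because the ester retards acid-catalysed dehydration.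

Step 2
Reactants: 2 methyl (5S,6R)-5,6-dihydroxycyclohexa-1,3-diene-1-carboxylate; 3 2,2-dimethoxypropane
Product: 4 methyl (5S,6R)-5,6-(isopropylidenedioxy)cyclohexa-1,3-diene-1-carboxylate
Conditions: 2,2-dimethoxypropane (3 equiv), p-TsOH·H2O (2 mol %), acetone, 0 °C to rt, 30 min; Et3N quench; kept cold and used at once
Reagents that add atoms: 2,2-dimethoxypropane 3, COC(C)(C)OC
Why: Acid-catalysed transketalisation of a cis-1,2-diol gives the cis-fused dioxolane, which blocks dehydration and shields the β face for the next step; the diene is used promptly because such ketals dimerise by Diels–Alder reaction on standing.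

Step 3
Reactants: 4 methyl (5S,6R)-5,6-(isopropylidenedioxy)cyclohexa-1,3-diene-1-carboxylate
Product: 6 methyl (3S,4S,5R,6R)-3,4-epoxy-5,6-(isopropylidenedioxy)cyclohex-1-ene-1-carboxylate, via bromohydrin 5 (not isolated)
Conditions: NBS (1.1 equiv), THF/H2O (4:1), 0 °C, dark; then K2CO3 (3 equiv), MeOH, 0 °C to rt
Reagents that add atoms: water, O; N-bromosuccinimide, O=C1CCC(=O)N1Br (its bromine is present only in 5 and is expelled on ring closure)
Why: Bromohydrin formation followed by Williamson-type closure: bromonium forms on the non-conjugated C3=C4 alkene from the open α face and water opens it anti at allylic C3 (3-OH β, 4-Br α). The C3 alkoxide then displaces bromide with inversion at C4, so the epoxide oxygen ends on the β face, syn to the ketal. The regioisomeric trans-bromohydrin would close to the same epoxide.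

Step 4
Reactants: 6 methyl (3S,4S,5R,6R)-3,4-epoxy-5,6-(isopropylidenedioxy)cyclohex-1-ene-1-carboxylate
Product: 7 methyl (3R,4S,5S,6R)-3,4-dihydroxy-5,6-(isopropylidenedioxy)cyclohex-1-ene-1-carboxylate
Conditions: HClO4 (5 mol %), THF/H2O (2:1), 0 °C; NaHCO3 quench as soon as 6 is consumed
Reagents that add atoms: water, O
Why: Acid-catalysed anti hydrolysis of a vinyl epoxide: water attacks allylic C3, which is remote from the ketal and not deactivated by a vicinal C–O bond, from the α face with inversion. O3 therefore ends trans to O4, and O4 keeps the β orientation inherited from the epoxide.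

Step 5
Reactants: 7 methyl (3R,4S,5S,6R)-3,4-dihydroxy-5,6-(isopropylidenedioxy)cyclohex-1-ene-1-carboxylate
Product: 8 methyl (3R,4R,5R,6R)-5,6-(isopropylidenedioxy)-3,4-[(1,1,3,3-tetraisopropyldisiloxane-1,3-diyl)dioxy]cyclohex-1-ene-1-carboxylate
Conditions: (i-Pr2SiCl)2O (1.05 equiv), imidazole (3 equiv), DMF, 0 °C to rt
Reagents that add atoms: 1,3-dichloro-1,1,3,3-tetraisopropyldisiloxane, CC(C)[Si](Cl)(C(C)C)O[Si](Cl)(C(C)C)C(C)C
Why: Double silylation of a vicinal trans-diol by a bifunctional silyl chloride; the seven-membered bridge can only span gauche oxygens, so it fixes O3/O4 diequatorial and thereby sets the half-chair in which O5 is axial and O6 pseudo-equatorial.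

Step 6
Reactants: 8 methyl (3R,4R,5R,6R)-5,6-(isopropylidenedioxy)-3,4-[(1,1,3,3-tetraisopropyldisiloxane-1,3-diyl)dioxy]cyclohex-1-ene-1-carboxylate
Product: 9 [(3R,4R,5R,6R)-5,6-(isopropylidenedioxy)-3,4-[(1,1,3,3-tetraisopropyldisiloxane-1,3-diyl)dioxy]cyclohex-1-en-1-yl]methanol
Conditions: i-Bu2AlH (2.5 equiv), CH2Cl2, −78 °C; aq. KNaC4H4O6 work-up
Reagents that add atoms: none
Why: 1,2-Reduction of an α,β-unsaturated ester to the allylic alcohol by an electrophilic aluminium hydride at low temperature; ketal and silyl ether are inert and no stereocentre is involved.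

Step 7
Reactants: 9 [(3R,4R,5R,6R)-5,6-(isopropylidenedioxy)-3,4-[(1,1,3,3-tetraisopropyldisiloxane-1,3-diyl)dioxy]cyclohex-1-en-1-yl]methanol; 10 benzoyl chloride
Product: 11 [(3R,4R,5R,6R)-5,6-(isopropylidenedioxy)-3,4-[(1,1,3,3-tetraisopropyldisiloxane-1,3-diyl)dioxy]cyclohex-1-en-1-yl]methyl benzoate
Conditions: BzCl (1.2 equiv), pyridine (3 equiv), DMAP (5 mol %), CH2Cl2, 0 °C
Reagents that add atoms: benzoyl chloride 10, O=C(Cl)c1ccccc1
Why: Nucleophilic-catalysed acylation of the only free hydroxyl, the primary allylic O7; nothing else in the molecule can compete.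

Step 8
Reactants: 11 [(3R,4R,5R,6R)-5,6-(isopropylidenedioxy)-3,4-[(1,1,3,3-tetraisopropyldisiloxane-1,3-diyl)dioxy]cyclohex-1-en-1-yl]methyl benzoate
Product: 12 [(3R,4R,5R,6R)-5,6-dihydroxy-3,4-[(1,1,3,3-tetraisopropyldisiloxane-1,3-diyl)dioxy]cyclohex-1-en-1-yl]methyl benzoate
Conditions: AcOH/H2O (4:1), 50 °C; toluene azeotrope
Reagents that add atoms: none
Why: Mild acid hydrolysis of the isopropylidene ketal; the hindered secondary disiloxane and the benzoate should tolerate warm aqueous acetic acid, and the weak acid does not promote acyl migration.

Step 9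
Reactants: 12 [(3R,4R,5R,6R)-5,6-dihydroxy-3,4-[(1,1,3,3-tetraisopropyldisiloxane-1,3-diyl)dioxy]cyclohex-1-en-1-yl]methyl benzoate; 13 trimethyl orthobenzoate
Product: 15 [(3R,4R,5R,6R)-5-(benzoyloxy)-6-hydroxy-3,4-[(1,1,3,3-tetraisopropyldisiloxane-1,3-diyl)dioxy]cyclohex-1-en-1-yl]methyl benzoate, via cyclic orthobenzoate 14 (not isolated)
Conditions: PhC(OMe)3 (1.5 equiv), CSA (5 mol %), MeCN, rt; then AcOH/H2O (4:1), 0 °C to rt
Reagents that add atoms: trimethyl orthobenzoate 13, COC(OC)(OC)c1ccccc1; water, O
Why: Orthoester exchange onto the cis-5,6-diol followed by mild hydrolysis (the cyclic-orthoester route to a monoester of a cis-diol, as used for pyranoside cis-diols). With the ring held so that O5 is axial, the hemiorthoester collapses under stereoelectronic control to the axial ester, giving the O5 benzoate with O6 free. No stereocentre is touched.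

Step 10
Reactants: 15 [(3R,4R,5R,6R)-5-(benzoyloxy)-6-hydroxy-3,4-[(1,1,3,3-tetraisopropyldisiloxane-1,3-diyl)dioxy]cyclohex-1-en-1-yl]methyl benzoate
Product: 16 [(3R,4S,5R,6R)-5-(benzoyloxy)-3,4,6-trihydroxycyclohex-1-en-1-yl]methyl benzoate
Conditions: HF·pyridine, pyridine/THF, 0 °C to rt; quench into pH 7 phosphate buffer
Reagents that add atoms: none
Why: Fluoride-driven cleavage of both Si–O bonds under mildly acidic conditions, where benzoates neither hydrolyse nor migrate; the descriptor at C4 changes from R to S only through the ranking change on loss of silicon.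

## Compound list

1 | methyl benzoate | COC(=O)c1ccccc1 | starting material
2 | methyl (5S,6R)-5,6-dihydroxycyclohexa-1,3-diene-1-carboxylate | COC(=O)C1=CC=C[C@H](O)[C@@H]1O | intermediate
3 | 2,2-dimethoxypropane | COC(C)(C)OC | starting material
4 | methyl (5S,6R)-5,6-(isopropylidenedioxy)cyclohexa-1,3-diene-1-carboxylate | COC(=O)C1=CC=C[C@H]2[C@@H]1OC(C)(C)O2 | intermediate
5 | methyl (3S,4R,5R,6R)-4-bromo-3-hydroxy-5,6-(isopropylidenedioxy)cyclohex-1-ene-1-carboxylate (bromohydrin; not isolated) | COC(=O)C1=C[C@H](O)[C@@H](Br)[C@H]2[C@@H]1OC(C)(C)O2 | intermediate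
6 | methyl (3S,4S,5R,6R)-3,4-epoxy-5,6-(isopropylidenedioxy)cyclohex-1-ene-1-carboxylate (epoxide syn to the ketal) | COC(=O)C1=C[C@@H]3O[C@@H]3[C@H]2[C@@H]1OC(C)(C)O2 | intermediate
7 | methyl (3R,4S,5S,6R)-3,4-dihydroxy-5,6-(isopropylidenedioxy)cyclohex-1-ene-1-carboxylate | COC(=O)C1=C[C@@H](O)[C@H](O)[C@H]2[C@@H]1OC(C)(C)O2 | intermediate
8 | methyl (3R,4R,5R,6R)-5,6-(isopropylidenedioxy)-3,4-[(1,1,3,3-tetraisopropyldisiloxane-1,3-diyl)dioxy]cyclohex-1-ene-1-carboxylate | COC(=O)C1=C[C@@H]4[C@H](O[Si](C(C)C)(C(C)C)O[Si](C(C)C)(C(C)C)O4)[C@H]2[C@@H]1OC(C)(C)O2 | intermediate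
9 | [(3R,4R,5R,6R)-5,6-(isopropylidenedioxy)-3,4-[(1,1,3,3-tetraisopropyldisiloxane-1,3-diyl)dioxy]cyclohex-1-en-1-yl]methanol | OCC1=C[C@@H]4[C@H](O[Si](C(C)C)(C(C)C)O[Si](C(C)C)(C(C)C)O4)[C@H]2[C@@H]1OC(C)(C)O2 | intermediate
10 | benzoyl chloride | O=C(Cl)c1ccccc1 | starting material
11 | [(3R,4R,5R,6R)-5,6-(isopropylidenedioxy)-3,4-[(1,1,3,3-tetraisopropyldisiloxane-1,3-diyl)dioxy]cyclohex-1-en-1-yl]methyl benzoate | O=C(OCC1=C[C@@H]4[C@H](O[Si](C(C)C)(C(C)C)O[Si](C(C)C)(C(C)C)O4)[C@H]2[C@@H]1OC(C)(C)O2)c1ccccc1 | intermediate
12 | [(3R,4R,5R,6R)-5,6-dihydroxy-3,4-[(1,1,3,3-tetraisopropyldisiloxane-1,3-diyl)dioxy]cyclohex-1-en-1-yl]methyl benzoate | O=C(OCC1=C[C@@H]4[C@H](O[Si](C(C)C)(C(C)C)O[Si](C(C)C)(C(C)C)O4)[C@H](O)[C@@H]1O)c1ccccc1 | intermediate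
13 | trimethyl orthobenzoate | COC(OC)(OC)c1ccccc1 | starting material
14 | 5,6-O-(α-methoxybenzylidene) cyclic orthobenzoate of 12 (both epimers at the orthoester carbon; not isolated) | O=C(OCC1=C[C@@H]4[C@H](O[Si](C(C)C)(C(C)C)O[Si](C(C)C)(C(C)C)O4)[C@H]2[C@@H]1OC(OC)(c3ccccc3)O2)c1ccccc1 | intermediate
15 | [(3R,4R,5R,6R)-5-(benzoyloxy)-6-hydroxy-3,4-[(1,1,3,3-tetraisopropyldisiloxane-1,3-diyl)dioxy]cyclohex-1-en-1-yl]methyl benzoate | O=C(OCC1=C[C@@H]4[C@H](O[Si](C(C)C)(C(C)C)O[Si](C(C)C)(C(C)C)O4)[C@H](OC(=O)c2ccccc2)[C@@H]1O)c1ccccc1 | intermediate
16 | [(3R,4S,5R,6R)-5-(benzoyloxy)-3,4,6-trihydroxycyclohex-1-en-1-yl]methyl benzoate | O=C(OCC1=C[C@@H](O)[C@H](O)[C@H](OC(=O)c2ccccc2)[C@@H]1O)c1ccccc1 | target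

## Step count and least certain steps

Total: 10 steps. Longest linear sequence: 10 steps, from 1 to 16; the route is fully linear.

Step 1 (key step). The most likely failure is low productivity: the lipophilic ester is toxic to the cells and poorly transferred into the aqueous phase, host esterases may hydrolyse it, and the dienediol may dehydrate to phenols during concentration. The fallback keeps the enzymatic dearomatisation but changes the arene. It replaces 1 by iodobenzene F1, which the same cells should convert to (1S,2S)-3-iodocyclohexa-3,5-diene-1,2-diol F2. Ketalisation with 3 would give (3aS,7aS)-4-iodo-2,2-dimethyl-3a,7a-dihydro-1,3-benzodioxole F3. Methoxycarbonylation of the vinyl iodide (CO, MeOH, Pd(OAc)2, PPh3, Et3N, DMF, 50 °C, zerovalent palladium formed in the flask) would rejoin the route at 4.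

Step 9. The risk is loss of regiocontrol in the breakdown of the hemiorthoester, or benzoyl shift from O5 to O6 afterwards, if the ring is less firmly held than the bridge suggests; the product would then be contaminated by the O6 ester. The fallback abandons stereoelectronic control for a tether and sets out from 9. Aqueous acetic acid removes the ketal to give the triol [(3R,4R,5R,6R)-5,6-dihydroxy-3,4-[(1,1,3,3-tetraisopropyldisiloxane-1,3-diyl)dioxy]cyclohex-1-en-1-yl]methanol F4. t-Bu2Si(OTf)2 with 2,6-lutidine should bridge the 1,3-related O6 and O7 as a six-membered silylene F5, leaving only O5 free. Benzoylation with 10 and DMAP gives F6. HF·pyridine removes both silicon bridges to give the 5-O-benzoyl tetraol F7. Acylation of the primary allylic O7 with 10 and 2,4,6-collidine at −40 °C returns to the route at 16.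

Step 4. Water may attack C4 instead of C3, or the ketal may hydrolyse before the epoxide is consumed, which would erase the distinction between the oxygen pairs. The fallback starts from 6 and uses a carboxylate nucleophile under anhydrous conditions: AcOH/NaOAc should open the epoxide at C3 to methyl (3R,4S,5S,6R)-3-acetoxy-4-hydroxy-5,6-(isopropylidenedioxy)cyclohex-1-ene-1-carboxylate F8 with the ketal untouched. Methanolysis (K2CO3 cat., MeOH, 0 °C) then rejoins the route at 7.

Step 8. The disiloxane bridge may open partially, or the O7 benzoyl may shift to O6, during the warm acidic ketal hydrolysis. The fallback gives up chemoselectivity and starts from 11. HF·pyridine followed by aqueous acetic acid removes both protecting groups to give [(3R,4S,5R,6R)-3,4,5,6-tetrahydroxycyclohex-1-en-1-yl]methyl benzoate F9. One equivalent of 13 with CSA gives a cis-fused cyclic orthobenzoate F10 (drawn across O5/O6; bridging across the other cis pair through O4 leads to the same result). Mild aqueous acid should open it to the ester on the lone axial oxygen O5, reaching the route at 16. This relies on the free tetraol preferring the half-chair with three (pseudo)equatorial hydroxyls, so it is less secure than the bridged main route.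

## Further compounds

F1 | step 1 | iodobenzene | Ic1ccccc1
F2 | step 1 | (1S,2S)-3-iodocyclohexa-3,5-diene-1,2-diol | IC1=CC=C[C@H](O)[C@@H]1O
F3 | step 1 | (3aS,7aS)-4-iodo-2,2-dimethyl-3a,7a-dihydro-1,3-benzodioxole | IC1=CC=C[C@H]2[C@@H]1OC(C)(C)O2
F4 | step 9 | [(3R,4R,5R,6R)-5,6-dihydroxy-3,4-[(1,1,3,3-tetraisopropyldisiloxane-1,3-diyl)dioxy]cyclohex-1-en-1-yl]methanol | OCC1=C[C@@H]4[C@H](O[Si](C(C)C)(C(C)C)O[Si](C(C)C)(C(C)C)O4)[C@H](O)[C@@H]1O
F5 | step 9 | (3R,4R,5R,6R)-6,7-O-(di-tert-butylsilylene)-3,4-O-(1,1,3,3-tetraisopropyldisiloxane-1,3-diyl) derivative of 1-(hydroxymethyl)cyclohex-1-ene-3,4,5,6-tetrol, 5-OH free | CC(C)(C)[Si]1(C(C)(C)C)OCC2=C[C@@H]4[C@H](O[Si](C(C)C)(C(C)C)O[Si](C(C)C)(C(C)C)O4)[C@H](O)[C@@H]2O1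
F6 | step 9 | 5-O-benzoate of F5 | CC(C)(C)[Si]1(C(C)(C)C)OCC2=C[C@@H]4[C@H](O[Si](C(C)C)(C(C)C)O[Si](C(C)C)(C(C)C)O4)[C@H](OC(=O)c3ccccc3)[C@@H]2O1
F7 | step 9 | (3R,4S,5R,6R)-3,4,6-trihydroxy-1-(hydroxymethyl)cyclohex-1-en-5-yl benzoate | OCC1=C[C@@H](O)[C@H](O)[C@H](OC(=O)c2ccccc2)[C@@H]1O
F8 | step 4 | methyl (3R,4S,5S,6R)-3-acetoxy-4-hydroxy-5,6-(isopropylidenedioxy)cyclohex-1-ene-1-carboxylate | COC(=O)C1=C[C@@H](OC(C)=O)[C@H](O)[C@H]2[C@@H]1OC(C)(C)O2
F9 | step 8 | [(3R,4S,5R,6R)-3,4,5,6-tetrahydroxycyclohex-1-en-1-yl]methyl benzoate | O=C(OCC1=C[C@@H](O)[C@H](O)[C@H](O)[C@@H]1O)c1ccccc1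
F10 | step 8 | 5,6-O-(α-methoxybenzylidene) cyclic orthobenzoate of F9 (both epimers at the orthoester carbon) | O=C(OCC1=C[C@@H](O)[C@H](O)[C@H]2[C@@H]1OC(OC)(c3ccccc3)O2)c1ccccc1
A1 | alternative 1 | furan | c1ccoc1
A2 | alternative 1 | 2-bromoacrolein | C=C(Br)C=O
A3 | alternative 1 | B-butyl-1,3,2-oxazaborolidin-5-one from N-tosyltryptophan (drawn as the (R)-tryptophan antipode) | CCCCB1OC(=O)[C@@H](Cc2c[nH]c3ccccc23)N1S(=O)(=O)c1ccc(C)cc1
A4 | alternative 1 | 2-bromo-7-oxabicyclo[2.2.1]hept-5-ene-2-carbaldehyde (exo formyl) | O=C[C@]1(Br)C[C@H]2C=C[C@@H]1O2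
A5 | alternative 2 | methyl (2E,4E)-5-(O-methylmandeloyloxy)penta-2,4-dienoate (one enantiomer; hand of the auxiliary not drawn here or in A7) | COC(=O)/C=C/C=C/OC(=O)C(OC)c1ccccc1
A6 | alternative 2 | vinylene carbonate | O=C1OC=CO1
A7 | alternative 2 | all-cis cycloadduct (C1 methyl ester, C4 O-methylmandelate, C5/C6 cyclic carbonate, C2=C3) | COC(=O)[C@@H]1C=C[C@H](OC(=O)C(OC)c2ccccc2)[C@@H]3OC(=O)O[C@H]13
A8 | alternative 3 | D-lyxo (E)-enoate aldehyde (ring numbering: C1=C2 enoate, C3 OTBS, C4/C5 isopropylidene ketal, C6 aldehyde) | COC(=O)/C=C/[C@@H](O[Si](C)(C)C(C)(C)C)[C@@H]1OC(C)(C)O[C@@H]1C=O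
A9 | alternative 3 | trimethylphosphine | CP(C)C
A10 | alternative 3 | methyl 3-O-TBS-4,5-O-isopropylidene-6-hydroxycyclohex-1-ene-1-carboxylate | COC(=O)C1=C[C@@H](O[Si](C)(C)C(C)(C)C)[C@@H]2OC(C)(C)O[C@@H]2[C@@H]1O
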